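Slowness is the place to start: dissolved target creeps into isomer of the product B, and counting that step's forward rate with no way back, its half-life is 1.7 min.

substrate 1.1 M; gas 83 mM (held); time 3.0 min

- target and crystals together at 3.0 min, in percent of the substrate charged
- the change that raises the amount of target and crystals together at 3.0 min, in percent of the substrate charged most ("none" if none brings more than 2 percentage points) (midnight / spring / dusk / dawn / none)
- amount of target and crystals together at 3.0 min, in percent of the substrate charged, after dawn

- midnight: doubling the dissolution coefficient of step 3, all else as stated
- spring: doubling the solubility in step 3, all else as stated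
- dusk: doubling the saturation concentration of gas, all else as stated
- dawn: doubling the transfer coefficient of step 5, all else as stated

- target is meant together with its crystals
- solid, in amounts per volume of the solution: crystals
- at the start none of reagent is dissolved
- run time (flask): 3.0 min

    substrate + reagent ⇌ target (K1 = 51 M⁻¹, k1 = 6.5 M⁻¹ s⁻¹)
    substrate + reagent ⇌ isomer of the product A (K2 = 30 M⁻¹, k2 = 2.3 M⁻¹ s⁻¹)
    crystals ⇌ target, rate k3*(cs3 - [target]) while solid is left; crystals form when [target] > cs3 (cs3 = 49 mM, k3 = 0.077 s⁻¹)
    target ⇌ isomer of the product B (K4 = 3.0, k4 = 0.0067 s⁻¹)
    gas ⇌ reagent, rate k5*(csat - [reagent]) (k5 = 1.0 s⁻¹, csat = 83 mM)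

In this flask substrate takes up reagent, which comes from the gas, and gives target or isomer of the product A, both reversibly. Target above its solubility falls out as crystals, and the creep acts on dissolved target.

Two numbers seem not to go together. Over the run the forward creep, counted with no way back, takes 70.1% of any dissolved target left to itself, yet a saturated solution holds 4.45% of the charge. So what does it cost?

Freeze what hardly moves. The gas can deliver the charge in 13.3 s, and excess target falls out with a time of 13.0 s, both shorter than the run. I therefore hold [reagent] at 83 mM and [target] at 49 mM. Substrate then stands at 1.05% of the charge and isomer of the product A at 2.62%. By my reckoning the saturated solution, refilled as it leaks, loses 5.37% of the charge by the forward creep over the run.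

The surge above saturation costs as well. Excess target creeps at 0.0067 s⁻¹, slower than the 0.077 s⁻¹ at which it falls out, so the toll, what creeps away per amount that becomes crystals, is 0.0870. With crystals taken as what remains, the creep takes 12.3%, and I expect 84.0%, counting no return from isomer of the product B.

Midnight cuts the toll to 0.0435. Spring costs 9 percentage points, dusk cuts substrate to 0.525%, and dawn leaves both frozen levels unmoved. My choice is midnight, and after dawn I expect 84.0%.

The forecast gives 86.5%, higher than my figure, then midnight and 86.6%, holding that “Only faster crystallisation (midnight) meaningfully cuts the time target spends dissolved”. The flask gives 86.6%, with midnight best at 2.7 points, and 86.7% after dawn.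

Set 0.077 s⁻¹ against 0.0067 s⁻¹ in this flask: its 82.1% of crystals at the toll, plus the forward loss from the saturated solution, make 12.5% forward, and with the backward turnover at 23% of the forward one, that nets 9.59%, with 9.58% standing as isomer of the product B. In the neighbour flask with 0.44 M of substrate, the same toll on 65.3% of crystals, plus that loss reckoned on the smaller charge, makes 19.1% forward, against 15.0% standing there.

All constants are invented; the rest is arithmetic.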